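**Assumption:** the SMILES has no stereocentres and no descriptor for the hindered C5–C1′ biaryl axis, so I treat the target as the constitution drawn. The route forms the axis without control (racemate); the atropisomers can be separated on a chiral stationary phase if one is wanted. The route is designed from known reaction classes and has not been run.

## Retrosynthetic overview

1. Last step: one acid treatment removes the naphthol MOM ether and the primary TBS ether.
2. The C5–C1′ biaryl bond is made late by Negishi coupling of a 5-bromoisoquinoline with a 1-naphthylzinc reagent.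
3. Isoquinoline: the pyridine ring is built onto a dimethoxybenzene by Friedel–Crafts acetylation, Sonogashira coupling and ammonia 6-endo annulation, then C5 bromination.
4. Naphthalene: the phenol ring is built onto an anisamide by ortho-metalation/methallylation and anionic amide annulation, then para-bromination and MOM protection.
5. Ring order: each bicycle is completed separately from a benzene, and the two are joined last.

## Route

**Step 1**
Reactants: 1, 1-bromo-3,5-dimethoxybenzene; 2, acetyl chloride
Product: 3, 1-(2-bromo-4,6-dimethoxyphenyl)ethan-1-one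
Conditions: AcCl, AlCl3 (1.2 equiv), CH2Cl2, −10 → 0 °C, 1 h
Reagents that add atoms: acetyl chloride (2), CC(Cl)=O
Why: Friedel–Crafts acylation goes para to one OMe and ortho to the other (the same site as the known Vilsmeier formylation of 1), and the short, cold reaction limits AlCl3 ortho-demethylation.

**Step 2**
Reactants: 3; 4, tert-butyldimethyl(prop-2-yn-1-yloxy)silane
Product: 5, 1-[2-(3-{[tert-butyl(dimethyl)silyl]oxy}prop-1-yn-1-yl)-4,6-dimethoxyphenyl]ethan-1-one
Conditions: PdCl2(PPh3)2 (5 mol%), CuI (5 mol%), Et3N/DMF, 70 °C
Reagents that add atoms: none beyond alkyne 4 (C#CCO[Si](C)(C)C(C)(C)C), listed as reactant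
Why: Sonogashira coupling; the ortho-acetyl group activates the C–Br bond for oxidative addition, and the ketone and silyl ether are inert.

**Step 3**
Reactants: 5
Product: 6, 3-({[tert-butyl(dimethyl)silyl]oxy}methyl)-6,8-dimethoxy-1-methylisoquinoline
Conditions: NH3 (7 M in MeOH), AgOTf (10 mol%), sealed tube, 100 °C
Reagents that add atoms: ammonia, N
Why: Tandem imination / silver-assisted 6-endo-dig annulation of an o-alkynyl aryl ketone (via the ketimine or the isochromenylium ion) gives the aromatic isoquinoline, with the acetyl carbon as C1 and the CH2OTBS-bearing alkyne carbon as C3.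

**Step 4**
Reactants: 6
Product: 7, 5-bromo-3-({[tert-butyl(dimethyl)silyl]oxy}methyl)-6,8-dimethoxy-1-methylisoquinoline
Conditions: NBS (1.0 equiv), MeCN, 0 °C → rt, dark
Reagents that add atoms: N-bromosuccinimide, O=C1CCC(=O)N1Br
Why: Electrophilic aromatic bromination goes to C5, the α-position para to 8-OMe and ortho to 6-OMe, in preference to C7 between the two methoxy groups; ionic conditions leave the 1-methyl group and silyl ether alone.

**Step 5**
Reactants: 8, N,N-diethyl-2-methoxybenzamide; 9, 3-bromo-2-methylprop-1-ene (methallyl bromide)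
Product: 10, N,N-diethyl-2-methoxy-6-(2-methylprop-2-en-1-yl)benzamide
Conditions: s-BuLi, TMEDA, THF, −78 °C; MgBr2·OEt2, −78 → 0 °C; methallyl bromide, → rt
Reagents that add atoms: methallyl bromide (9), CC(=C)CBr
Why: Directed ortho-metalation; the diethylamide outranks OMe as director, so lithiation occurs at C6, and transmetalation to magnesium gives clean allylation.

**Step 6**
Reactants: 10
Product: 11, 8-methoxy-3-methylnaphthalen-1-ol
Conditions: LDA (2.5 equiv), THF, −78 °C → rt; aq. NH4Cl
Reagents that add atoms: none
Why: Anionic amide annulation of an o-allylbenzamide: the benzylic/allylic anion attacks the amide through its terminal carbon, Et2N⁻ is lost, and the enone tautomerises to the naphthol with OH peri to OMe.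

**Step 7**
Reactants: 11
Product: 12, 4-bromo-8-methoxy-3-methylnaphthalen-1-ol
Conditions: NBS (1.0 equiv), MeCN, −20 → 0 °C, dark
Reagents that add atoms: N-bromosuccinimide, O=C1CCC(=O)N1Br
Why: Electrophilic bromination of a 1-naphthol in MeCN is para-selective (α-position); the free OH is the strongest donor, so the phenol ring reacts, and C2 is more hindered than C4.

**Step 8**
Reactants: 12
Product: 13, 1-bromo-5-methoxy-4-(methoxymethoxy)-2-methylnaphthalene
Conditions: NaH, MOMCl, DMF, 0 °C → rt
Reagents that add atoms: chloromethyl methyl ether (MOMCl), COCCl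
Why: Williamson-type O-alkylation of the naphthoxide; the MOM ether tolerates organolithium and organozinc reagents and is acid-labile for the final step.

**Step 9**
Reactants: 13; 7
Product: 14, 3-({[tert-butyl(dimethyl)silyl]oxy}methyl)-6,8-dimethoxy-5-[5-methoxy-4-(methoxymethoxy)-2-methylnaphthalen-1-yl]-1-methylisoquinoline (racemic axis)
Conditions: 13 (1.5 equiv), t-BuLi (2 equiv per 13), THF, −78 °C; ZnCl2, −78 °C → rt; then 7, Pd2(dba)3 (2 mol%), RuPhos (8 mol%), THF/NMP, 70 °C
Reagents that add atoms: none (both fragments are numbered reactants; Li and Zn are not retained)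
Why: Negishi coupling with a bulky dialkylbiarylphosphine ligand is a standard solution for tetra-ortho-substituted biaryls, and the mild arylzinc does not deprotonate the 1-methyl group or touch the silyl ether; no stereocentre is formed and the axis is racemic.

**Step 10**
Reactants: 14
Product: 15, [5-(4-hydroxy-5-methoxy-2-methylnaphthalen-1-yl)-6,8-dimethoxy-1-methylisoquinolin-3-yl]methanol (ancistrobenomine A)
Conditions: 3 M HCl in MeOH, 40 °C; then aq. NaHCO3
Reagents that add atoms: none
Why: Acid-catalysed acetal cleavage (MOM) and silyl ether solvolysis (TBS) occur together, while the aryl methyl ethers, the isoquinoline and the hindered axis are unaffected.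

## Compound list

1 | 1-bromo-3,5-dimethoxybenzene | COc1cc(Br)cc(OC)c1 | starting material
2 | acetyl chloride | CC(Cl)=O | starting material
3 | 1-(2-bromo-4,6-dimethoxyphenyl)ethan-1-one | CC(=O)c1c(Br)cc(OC)cc1OC | intermediate
4 | tert-butyldimethyl(prop-2-yn-1-yloxy)silane | C#CCO[Si](C)(C)C(C)(C)C | starting material
5 | 1-[2-(3-{[tert-butyl(dimethyl)silyl]oxy}prop-1-yn-1-yl)-4,6-dimethoxyphenyl]ethan-1-one | CC(=O)c1c(C#CCO[Si](C)(C)C(C)(C)C)cc(OC)cc1OC | intermediate
6 | 3-({[tert-butyl(dimethyl)silyl]oxy}methyl)-6,8-dimethoxy-1-methylisoquinoline | COc1cc(OC)c2c(C)nc(CO[Si](C)(C)C(C)(C)C)cc2c1 | intermediate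
7 | 5-bromo-3-({[tert-butyl(dimethyl)silyl]oxy}methyl)-6,8-dimethoxy-1-methylisoquinoline | COc1cc(OC)c2c(C)nc(CO[Si](C)(C)C(C)(C)C)cc2c1Br | intermediate
8 | N,N-diethyl-2-methoxybenzamide (if not stocked, one step from 2-methoxybenzoyl chloride and Et2NH) | CCN(CC)C(=O)c1ccccc1OC | starting material
9 | 3-bromo-2-methylprop-1-ene | CC(=C)CBr | starting material
10 | N,N-diethyl-2-methoxy-6-(2-methylprop-2-en-1-yl)benzamide | CCN(CC)C(=O)c1c(CC(C)=C)cccc1OC | intermediate
11 | 8-methoxy-3-methylnaphthalen-1-ol | COc1cccc2cc(C)cc(O)c12 | intermediate
12 | 4-bromo-8-methoxy-3-methylnaphthalen-1-ol | COc1cccc2c(Br)c(C)cc(O)c12 | intermediate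
13 | 1-bromo-5-methoxy-4-(methoxymethoxy)-2-methylnaphthalene | COCOc1cc(C)c(Br)c2cccc(OC)c12 | intermediate
14 | 3-({[tert-butyl(dimethyl)silyl]oxy}methyl)-6,8-dimethoxy-5-[5-methoxy-4-(methoxymethoxy)-2-methylnaphthalen-1-yl]-1-methylisoquinoline | COCOc1cc(C)c(-c2c(OC)cc(OC)c3c(C)nc(CO[Si](C)(C)C(C)(C)C)cc23)c2cccc(OC)c12 | intermediate
15 | ancistrobenomine A | COc1cc(OC)c2c(C)nc(CO)cc2c1-c1c(C)cc(O)c2c(OC)cccc12 | target

## Totals

Total steps: 10. Longest linear sequence: 6 (steps 1–4, 9, 10 or steps 5–8, 9, 10).

## Three steps most likely to fail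

1. **Step 9, tetra-ortho-substituted biaryl coupling with an electron-rich bromide.** Fallback: close the axis intramolecularly by the biaryl-lactone strategy. Esterify a 6-hydroxyisoquinoline with the 1-bromo-2-naphthoic acid analogue of 13, perform Pd-catalysed intramolecular C–H arylation at C5, then reduce the lactone carbonyl to the 2′-methyl group and O-methylate O6.

2. **Step 3, imination/annulation of a 2,6-disubstituted, electron-rich ketone.** Fallback: Bischler–Napieralski construction. Condense 3,5-dimethoxybenzaldehyde with methyl 2-acetamido-2-(dimethoxyphosphoryl)acetate (HWE), hydrogenate, cyclise with POCl3, dehydrogenate to methyl 6,8-dimethoxy-1-methylisoquinoline-3-carboxylate and reduce the ester to CH2OH.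

3. **Step 7, para- versus ortho-bromination (or over-oxidation) of the electron-rich naphthol.** Fallback: fix the C1′ handle from a quinone and reverse the coupling polarity. Take plumbagin through O-methylation, reduction to the hydroquinone, selective triflation of the non-hydrogen-bonded 1-OH and MOM protection of the 4-OH; then Suzuki-couple this 1-naphthyl triflate with the 5-boronate made from 7 by Miyaura borylation.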